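**Retrosynthetic overview**

- Ring A is the terminal guaiacyl phenol, ring B the central arene and ring C the arene with the propenol chain; primes mark the outer dihydrobenzofuran fused to ring C. The strategy rests on C3′, which is bonded to ring C at C3a′ and carries an exocyclic CH2OH trans to ring B on C2′. This is the pattern left by 5-exo addition of a C3a′ aryl radical to a vinyl group on C2′ with oxygen capture at the terminal carbon; C3/C3a/C2 of the inner unit repeat it.
- The target comes from a bis(aminoxymethyl) aldehyde by olefination of the ring C formyl group, N–O cleavage, ester reduction and desilylation.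
- Inner dihydrofuran: C3–C3a by aryl radical 5-exo closure with TEMPO capture of an iodoaryl (S)-allyl ether. That ether comes from iridium-catalysed asymmetric allylic etherification of the ring B iodophenol with the ring A cinnamyl carbonate.
- The ring B iodophenol comes from the outer-unit aldehyde by desilylation and ortho-iodination. The outer dihydrofuran (C3′–C3a′) comes from the same radical closure on the ether made from the same carbonate and 5-iodovanillin.
- Order of ring formation: outer dihydrofuran first (step 6), inner dihydrofuran second (step 10). One cinnamyl carbonate, made from vanillin, supplies both ring B and ring A.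

Key step: step 6

Assumption: the (Sa,Sc,Sc) phosphoramidite L (from (S)-BINOL and bis[(S)-1-phenylethyl]amine) is taken to give the (S) branched aryl ether from an (E)-cinnamyl carbonate, by analogy with the sense known for heteroatom nucleophiles; if the sense proves opposite, the enantiomeric ligand is used in steps 5 and 9.

**Route**

Step 1
Reactants: 1 vanillin
Product: 2 3-methoxy-4-(triisopropylsilyloxy)benzaldehyde
Conditions: i-Pr3SiCl, imidazole, DMF, rt
Reagents that add atoms: chlorotriisopropylsilane, CC(C)[Si](Cl)(C(C)C)C(C)C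
Why: Imidazole-promoted O-silylation of the phenol gives an aryl silyl ether that should withstand the later base, hydride and radical conditions.

Step 2
Reactants: 2 3-methoxy-4-(triisopropylsilyloxy)benzaldehyde; 3 triethyl phosphonoacetate
Product: 4 ethyl (E)-3-[3-methoxy-4-(triisopropylsilyloxy)phenyl]prop-2-enoate
Conditions: NaH, THF, 0 °C to rt
Reagents that add atoms: none
Why: Horner–Wadsworth–Emmons olefination of a non-enolisable aryl aldehyde with the stabilised phosphonate anion should give the (E)-cinnamate.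

Step 3
Reactants: 4 ethyl (E)-3-[3-methoxy-4-(triisopropylsilyloxy)phenyl]prop-2-enoate
Product: 5 (E)-3-[3-methoxy-4-(triisopropylsilyloxy)phenyl]prop-2-en-1-ol
Conditions: i-Bu2AlH (2.5 equiv), CH2Cl2, −78 to 0 °C; aq. potassium sodium tartrate
Reagents that add atoms: none
Why: 1,2-Reduction of the unsaturated ester by i-Bu2AlH should give the allylic alcohol and leave the alkene and the aryl silyl ether untouched.

Step 4
Reactants: 5 (E)-3-[3-methoxy-4-(triisopropylsilyloxy)phenyl]prop-2-en-1-ol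
Product: 6 methyl (E)-3-[3-methoxy-4-(triisopropylsilyloxy)phenyl]allyl carbonate
Conditions: ClCO2Me, pyridine, CH2Cl2, 0 °C
Reagents that add atoms: methyl chloroformate, COC(=O)Cl
Why: O-Acylation of the primary allylic alcohol with a chloroformate gives the methyl carbonate, the usual leaving group for iridium-catalysed allylic substitution.

Step 5
Reactants: 6 methyl (E)-3-[3-methoxy-4-(triisopropylsilyloxy)phenyl]allyl carbonate; 7 5-iodovanillin
Product: 8 3-iodo-5-methoxy-4-{(S)-1-[3-methoxy-4-(triisopropylsilyloxy)phenyl]allyloxy}benzaldehyde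
Conditions: 7 (1.5 equiv), LiOt-Bu (1.5 equiv), THF; then 6, [Ir(cod)Cl]2 (2 mol%), (Sa,Sc,Sc)-L (4 mol%, n-PrNH2-activated), THF, rt
Reagents that add atoms: none
Why: Iridium-catalysed asymmetric allylic etherification, in which the lithium aryloxide attacks the aryl-bearing terminus of the allyl complex of the cyclometalated iridium–phosphoramidite catalyst, should give the branched ether, with the ligand fixing the (S) benzylic centre.

Step 6
Reactants: 8 3-iodo-5-methoxy-4-{(S)-1-[3-methoxy-4-(triisopropylsilyloxy)phenyl]allyloxy}benzaldehyde; 9 TEMPO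
Product: 10 (2S,3R)-7-methoxy-2-[3-methoxy-4-(triisopropylsilyloxy)phenyl]-3-[(2,2,6,6-tetramethylpiperidin-1-yl)oxymethyl]-2,3-dihydrobenzofuran-5-carbaldehyde (trans)
Conditions: Bu3SnH (4 equiv, in portions), TEMPO (6 equiv), PhH, 70 °C
Reagents that add atoms: none
Why: Bu3Sn•, released when TEMPO abstracts hydrogen from Bu3SnH, removes the iodine atom of 8, and the σ aryl radical at C3a′ adds to the internal carbon of the vinyl group on C2′ before it can meet the nitroxide or the stannane. The closest known reaction type is the tin hydride/TEMPO aryl radical–alkene cyclization with nitroxide capture, established for N-allyl-2-iodoanilines and 2-iodoaryl allyl ethers. The outer dihydrofuran ring closes in the 5-exo-trig mode (bond C3′–C3a′), the 6-endo mode being far slower for an ortho-allyloxyaryl radical. The new centre C3′ is controlled by the existing C2′ centre: in the chair-like Beckwith–Houk transition state the ring B aryl group lies pseudo-equatorial, so the CH2 radical, and after capture the CH2O–N group, ends trans to it, giving (2′S,3′R). The step needs capture of the primary radical by TEMPO to outrun hydrogen transfer, which the excess nitroxide and the portionwise addition of Bu3SnH should secure, and it needs C2′ to stay intact, which holds because no bond to C2′ is broken. The formyl group and the aryl silyl ether should not be attacked by stannyl or carbon radicals under these conditions.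

Step 7
Reactants: 10 (2S,3R)-7-methoxy-2-[3-methoxy-4-(triisopropylsilyloxy)phenyl]-3-[(2,2,6,6-tetramethylpiperidin-1-yl)oxymethyl]-2,3-dihydrobenzofuran-5-carbaldehyde
Product: 11 (2S,3R)-2-(4-hydroxy-3-methoxyphenyl)-7-methoxy-3-[(2,2,6,6-tetramethylpiperidin-1-yl)oxymethyl]-2,3-dihydrobenzofuran-5-carbaldehyde
Conditions: Bu4NF (1.1 equiv), AcOH (1.1 equiv), THF, 0 °C
Reagents that add atoms: none
Why: Fluoride-mediated desilylation frees the ring B phenol, and the acetic acid buffer keeps the product from standing as a free phenoxide.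

Step 8
Reactants: 11 (2S,3R)-2-(4-hydroxy-3-methoxyphenyl)-7-methoxy-3-[(2,2,6,6-tetramethylpiperidin-1-yl)oxymethyl]-2,3-dihydrobenzofuran-5-carbaldehyde
Product: 12 (2S,3R)-2-(4-hydroxy-3-iodo-5-methoxyphenyl)-7-methoxy-3-[(2,2,6,6-tetramethylpiperidin-1-yl)oxymethyl]-2,3-dihydrobenzofuran-5-carbaldehyde
Conditions: I2 (1.05 equiv), NaHCO3, THF–H2O, 0 °C to rt
Reagents that add atoms: iodine, II
Why: Electrophilic aromatic iodination under mildly basic conditions should go to the only free position ortho to the phenol oxygen of ring B (para is blocked), while ring C is deactivated by its formyl group and carries no free phenol.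

Step 9
Reactants: 12 (2S,3R)-2-(4-hydroxy-3-iodo-5-methoxyphenyl)-7-methoxy-3-[(2,2,6,6-tetramethylpiperidin-1-yl)oxymethyl]-2,3-dihydrobenzofuran-5-carbaldehyde; 6 methyl (E)-3-[3-methoxy-4-(triisopropylsilyloxy)phenyl]allyl carbonate
Product: 13 (2S,3R)-2-(3-iodo-5-methoxy-4-{(S)-1-[3-methoxy-4-(triisopropylsilyloxy)phenyl]allyloxy}phenyl)-7-methoxy-3-[(2,2,6,6-tetramethylpiperidin-1-yl)oxymethyl]-2,3-dihydrobenzofuran-5-carbaldehyde
Conditions: 12, LiOt-Bu (1.0 equiv), THF; then 6 (1.5 equiv), [Ir(cod)Cl]2 (2 mol%), (Sa,Sc,Sc)-L (4 mol%, n-PrNH2-activated), THF, rt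
Reagents that add atoms: none
Why: The same iridium-catalysed asymmetric allylic etherification should give the branched ether, the new (S) centre being set by the ligand because the existing centres are remote from the allyl terminus.

Step 10
Reactants: 13 (2S,3R)-2-(3-iodo-5-methoxy-4-{(S)-1-[3-methoxy-4-(triisopropylsilyloxy)phenyl]allyloxy}phenyl)-7-methoxy-3-[(2,2,6,6-tetramethylpiperidin-1-yl)oxymethyl]-2,3-dihydrobenzofuran-5-carbaldehyde; 9 TEMPO
Product: 14 (2S,3R)-7-methoxy-2-{(2S,3R)-7-methoxy-2-[3-methoxy-4-(triisopropylsilyloxy)phenyl]-3-[(2,2,6,6-tetramethylpiperidin-1-yl)oxymethyl]-2,3-dihydrobenzofuran-5-yl}-3-[(2,2,6,6-tetramethylpiperidin-1-yl)oxymethyl]-2,3-dihydrobenzofuran-5-carbaldehyde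
Conditions: Bu3SnH (4 equiv, in portions), TEMPO (6 equiv), PhH, 70 °C
Reagents that add atoms: none
Why: The same tin hydride/TEMPO aryl radical 5-exo-trig cyclization closes the inner dihydrofuran on ring B, the ring A aryl group on C2 taking the pseudo-equatorial place so that C3 forms trans to it, while the first alkoxyamine, a primary one, is stable at this temperature.

Step 11
Reactants: 14 the bis(aminoxymethyl) aldehyde of step 10; 3 triethyl phosphonoacetate
Product: 15 ethyl (E)-3-{(2S,3R)-7-methoxy-2-[(2S,3R)-7-methoxy-2-[3-methoxy-4-(triisopropylsilyloxy)phenyl]-3-[(2,2,6,6-tetramethylpiperidin-1-yl)oxymethyl]-2,3-dihydrobenzofuran-5-yl]-3-[(2,2,6,6-tetramethylpiperidin-1-yl)oxymethyl]-2,3-dihydrobenzofuran-5-yl}prop-2-enoate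
Conditions: NaH, THF, 0 °C to rt
Reagents that add atoms: none
Why: Horner–Wadsworth–Emmons olefination of the ring C aldehyde, in a substrate with no acidic site, should give the (E)-acrylate.

Step 12
Reactants: 15 the bis(aminoxymethyl) acrylate of step 11
Product: 16 ethyl (E)-3-{(2S,3R)-3-(hydroxymethyl)-2-[(2S,3R)-3-(hydroxymethyl)-7-methoxy-2-[3-methoxy-4-(triisopropylsilyloxy)phenyl]-2,3-dihydrobenzofuran-5-yl]-7-methoxy-2,3-dihydrobenzofuran-5-yl}prop-2-enoate
Conditions: Zn dust, AcOH–THF–H2O (3:1:1), 50–70 °C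
Reagents that add atoms: none
Why: Reductive N–O cleavage of alkoxyamines by zinc in acetic acid should free both primary alcohols without reducing the cinnamate or cleaving the benzylic ethers; a partly lost aryl silyl ether would do no harm because that phenol is free in the target.

Step 13
Reactants: 16 the diol ester of step 12
Product: 17 (E)-3-{(2S,3R)-3-(hydroxymethyl)-2-[(2S,3R)-3-(hydroxymethyl)-7-methoxy-2-[3-methoxy-4-(triisopropylsilyloxy)phenyl]-2,3-dihydrobenzofuran-5-yl]-7-methoxy-2,3-dihydrobenzofuran-5-yl}prop-2-en-1-ol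
Conditions: i-Bu2AlH (6 equiv), CH2Cl2, −78 to 0 °C; aq. potassium sodium tartrate
Reagents that add atoms: none
Why: 1,2-Reduction of the unsaturated ester by excess i-Bu2AlH, two equivalents being used up by the free hydroxyl groups, should give the (E)-allylic alcohol.

Step 14
Reactants: 17 the silylated triol of step 13
Product: 18 CNP0250921.2, (E)-3-{(2S,3R)-2-[(2S,3R)-2-(4-hydroxy-3-methoxyphenyl)-3-(hydroxymethyl)-7-methoxy-2,3-dihydrobenzofuran-5-yl]-3-(hydroxymethyl)-7-methoxy-2,3-dihydrobenzofuran-5-yl}prop-2-en-1-ol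
Conditions: Bu4NF (1.2 equiv), AcOH (1.2 equiv), THF, 0 °C
Reagents that add atoms: none
Why: Fluoride-mediated desilylation frees the ring A phenol under buffered conditions that should leave the two benzylic aryl ethers and the allylic alcohol alone.

**Compound list**

1 | vanillin | COc1cc(C=O)ccc1O | starting material
2 | 3-methoxy-4-(triisopropylsilyloxy)benzaldehyde | COc1cc(C=O)ccc1O[Si](C(C)C)(C(C)C)C(C)C | intermediate
3 | triethyl phosphonoacetate | CCOC(=O)CP(=O)(OCC)OCC | starting material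
4 | ethyl (E)-3-[3-methoxy-4-(triisopropylsilyloxy)phenyl]prop-2-enoate | CCOC(=O)/C=C/c1ccc(O[Si](C(C)C)(C(C)C)C(C)C)c(OC)c1 | intermediate
5 | (E)-3-[3-methoxy-4-(triisopropylsilyloxy)phenyl]prop-2-en-1-ol | OC/C=C/c1ccc(O[Si](C(C)C)(C(C)C)C(C)C)c(OC)c1 | intermediate
6 | methyl (E)-3-[3-methoxy-4-(triisopropylsilyloxy)phenyl]allyl carbonate | COC(=O)OC/C=C/c1ccc(O[Si](C(C)C)(C(C)C)C(C)C)c(OC)c1 | intermediate
7 | 5-iodovanillin | COc1cc(C=O)cc(I)c1O | starting material
8 | 3-iodo-5-methoxy-4-{(S)-1-[3-methoxy-4-(triisopropylsilyloxy)phenyl]allyloxy}benzaldehyde | COc1cc([C@H](C=C)Oc2c(OC)cc(C=O)cc2I)ccc1O[Si](C(C)C)(C(C)C)C(C)C | intermediate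
9 | TEMPO (2,2,6,6-tetramethylpiperidin-1-oxyl) | CC1(C)CCCC(C)(C)N1[O] | starting material
10 | (2S,3R)-7-methoxy-2-[3-methoxy-4-(triisopropylsilyloxy)phenyl]-3-[(2,2,6,6-tetramethylpiperidin-1-yl)oxymethyl]-2,3-dihydrobenzofuran-5-carbaldehyde | COc1cc([C@H]2Oc3c(OC)cc(C=O)cc3[C@@H]2CON4C(C)(C)CCCC4(C)C)ccc1O[Si](C(C)C)(C(C)C)C(C)C | intermediate
11 | (2S,3R)-2-(4-hydroxy-3-methoxyphenyl)-7-methoxy-3-[(2,2,6,6-tetramethylpiperidin-1-yl)oxymethyl]-2,3-dihydrobenzofuran-5-carbaldehyde | COc1cc([C@H]2Oc3c(OC)cc(C=O)cc3[C@@H]2CON4C(C)(C)CCCC4(C)C)ccc1O | intermediate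
12 | (2S,3R)-2-(4-hydroxy-3-iodo-5-methoxyphenyl)-7-methoxy-3-[(2,2,6,6-tetramethylpiperidin-1-yl)oxymethyl]-2,3-dihydrobenzofuran-5-carbaldehyde | COc1cc([C@H]2Oc3c(OC)cc(C=O)cc3[C@@H]2CON4C(C)(C)CCCC4(C)C)cc(I)c1O | intermediate
13 | (2S,3R)-2-(3-iodo-5-methoxy-4-{(S)-1-[3-methoxy-4-(triisopropylsilyloxy)phenyl]allyloxy}phenyl)-7-methoxy-3-[(2,2,6,6-tetramethylpiperidin-1-yl)oxymethyl]-2,3-dihydrobenzofuran-5-carbaldehyde | COc1cc([C@H](C=C)Oc2c(OC)cc([C@H]3Oc4c(OC)cc(C=O)cc4[C@@H]3CON5C(C)(C)CCCC5(C)C)cc2I)ccc1O[Si](C(C)C)(C(C)C)C(C)C | intermediate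
14 | (2S,3R)-7-methoxy-2-{(2S,3R)-7-methoxy-2-[3-methoxy-4-(triisopropylsilyloxy)phenyl]-3-[(2,2,6,6-tetramethylpiperidin-1-yl)oxymethyl]-2,3-dihydrobenzofuran-5-yl}-3-[(2,2,6,6-tetramethylpiperidin-1-yl)oxymethyl]-2,3-dihydrobenzofuran-5-carbaldehyde | COc1cc([C@H]2Oc3c(OC)cc([C@H]4Oc5c(OC)cc(C=O)cc5[C@@H]4CON6C(C)(C)CCCC6(C)C)cc3[C@@H]2CON7C(C)(C)CCCC7(C)C)ccc1O[Si](C(C)C)(C(C)C)C(C)C | intermediate
15 | ethyl (E)-3-{(2S,3R)-7-methoxy-2-[(2S,3R)-7-methoxy-2-[3-methoxy-4-(triisopropylsilyloxy)phenyl]-3-[(2,2,6,6-tetramethylpiperidin-1-yl)oxymethyl]-2,3-dihydrobenzofuran-5-yl]-3-[(2,2,6,6-tetramethylpiperidin-1-yl)oxymethyl]-2,3-dihydrobenzofuran-5-yl}prop-2-enoate | COc1cc([C@H]2Oc3c(OC)cc([C@H]4Oc5c(OC)cc(/C=C/C(=O)OCC)cc5[C@@H]4CON6C(C)(C)CCCC6(C)C)cc3[C@@H]2CON7C(C)(C)CCCC7(C)C)ccc1O[Si](C(C)C)(C(C)C)C(C)C | intermediate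
16 | ethyl (E)-3-{(2S,3R)-3-(hydroxymethyl)-2-[(2S,3R)-3-(hydroxymethyl)-7-methoxy-2-[3-methoxy-4-(triisopropylsilyloxy)phenyl]-2,3-dihydrobenzofuran-5-yl]-7-methoxy-2,3-dihydrobenzofuran-5-yl}prop-2-enoate | COc1cc([C@H]2Oc3c(OC)cc([C@H]4Oc5c(OC)cc(/C=C/C(=O)OCC)cc5[C@@H]4CO)cc3[C@@H]2CO)ccc1O[Si](C(C)C)(C(C)C)C(C)C | intermediate
17 | (E)-3-{(2S,3R)-3-(hydroxymethyl)-2-[(2S,3R)-3-(hydroxymethyl)-7-methoxy-2-[3-methoxy-4-(triisopropylsilyloxy)phenyl]-2,3-dihydrobenzofuran-5-yl]-7-methoxy-2,3-dihydrobenzofuran-5-yl}prop-2-en-1-ol | COc1cc([C@H]2Oc3c(OC)cc([C@H]4Oc5c(OC)cc(/C=C/CO)cc5[C@@H]4CO)cc3[C@@H]2CO)ccc1O[Si](C(C)C)(C(C)C)C(C)C | intermediate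
18 | CNP0250921.2, (E)-3-{(2S,3R)-2-[(2S,3R)-2-(4-hydroxy-3-methoxyphenyl)-3-(hydroxymethyl)-7-methoxy-2,3-dihydrobenzofuran-5-yl]-3-(hydroxymethyl)-7-methoxy-2,3-dihydrobenzofuran-5-yl}prop-2-en-1-ol | COc1cc([C@H]2Oc3c(OC)cc([C@H]4Oc5c(OC)cc(/C=C/CO)cc5[C@@H]4CO)cc3[C@@H]2CO)ccc1O | target

**Step count**

Total steps: 14. Longest linear sequence: 14 steps (steps 1 to 14; carbonate 6 is used in steps 5 and 9).

**Steps most likely to fail**

Step 5. The doubly ortho-substituted, acceptor-bearing aryloxide may attack the allyl complex slowly. The product, an allylic ether with a good aryloxide leaving group on an electron-rich cinnamyl unit, may be re-ionised by the catalyst. Both processes would erode branched selectivity and enantiomeric purity. The fallback changes the electronic class of the coupling partner and sets out from 7 and 6. The aldehyde of 7 is masked with ethylene glycol (TsOH cat., PhMe, Dean–Stark) as 4-(1,3-dioxolan-2-yl)-2-iodo-6-methoxyphenol F1, whose phenoxide is a stronger nucleophile and a poorer leaving group. Its lithium salt is coupled with 6 under the iridium catalysis of step 5 to give 2-(3-iodo-5-methoxy-4-{(S)-1-[3-methoxy-4-(triisopropylsilyloxy)phenyl]allyloxy}phenyl)-1,3-dioxolane F2. Mild hydrolysis (pyridinium tosylate, acetone–H2O, rt) returns the aldehyde, and the route is rejoined at 8.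

Step 6. Hydrogen transfer from the stannane to the aryl or cyclized radical, or coupling of the aryl radical with the nitroxide before ring closure, may compete with the wanted closure and capture. Incomplete trans selectivity would have to be met by chromatographic separation. The fallback separates radical generation from oxygen capture and sets out from 8. Na[Co(salen)] (monovalent cobalt, made from Co(salen), Co(C16H14N2O2), with 1% Na/Hg in THF) is added in the dark at rt. The aryl radical cyclizes 5-exo and the primary radical is held by divalent cobalt as {[(2S,3S)-5-formyl-7-methoxy-2-[3-methoxy-4-(triisopropylsilyloxy)phenyl]-2,3-dihydrobenzofuran-3-yl]methyl}[N,N′-ethylenebis(salicylideneiminato)]cobalt F3 (trivalent cobalt). Irradiation of this complex with visible light in the presence of 9 (CH2Cl2, rt) homolyses the Co–C bond and the nitroxide captures the radical, so the route is rejoined at 10.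

Step 9. Once the ring B phenoxide is formed, the para-hydroxybenzyl aryl ether of the outer dihydrofuran may open through a quinone methide, and the hindered phenoxide may substitute sluggishly. The fallback reverses the direction of growth, so that no ring B phenoxide is ever formed; it sets out from 10, whose formyl-bearing arene now becomes ring B and whose silylated aryl group becomes ring A. Olefination of 10 with 3 (NaH, THF) gives ethyl (E)-3-{(2S,3R)-7-methoxy-2-[3-methoxy-4-(triisopropylsilyloxy)phenyl]-3-[(2,2,6,6-tetramethylpiperidin-1-yl)oxymethyl]-2,3-dihydrobenzofuran-5-yl}prop-2-enoate F4. Reduction with i-Bu2AlH gives (E)-3-{(2S,3R)-7-methoxy-2-[3-methoxy-4-(triisopropylsilyloxy)phenyl]-3-[(2,2,6,6-tetramethylpiperidin-1-yl)oxymethyl]-2,3-dihydrobenzofuran-5-yl}prop-2-en-1-ol F5, and ClCO2Me/pyridine gives the corresponding allyl methyl carbonate F6. Iridium-catalysed etherification of F6 with the lithium salt of 7, under the conditions of step 5, gives (2S,3R)-5-[(S)-1-(4-formyl-2-iodo-6-methoxyphenoxy)allyl]-7-methoxy-2-[3-methoxy-4-(triisopropylsilyloxy)phenyl]-3-[(2,2,6,6-tetramethylpiperidin-1-yl)oxymethyl]-2,3-dihydrobenzofuran F7. Cyclization of F7 with Bu3SnH and 9, as in step 6, rejoins the route at 14.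

**Further compounds**

F1 | step 5 | 4-(1,3-dioxolan-2-yl)-2-iodo-6-methoxyphenol | COc1cc(C2OCCO2)cc(I)c1O
F2 | step 5 | 2-(3-iodo-5-methoxy-4-{(S)-1-[3-methoxy-4-(triisopropylsilyloxy)phenyl]allyloxy}phenyl)-1,3-dioxolane | COc1cc([C@H](C=C)Oc2c(OC)cc(C3OCCO3)cc2I)ccc1O[Si](C(C)C)(C(C)C)C(C)C
F3 | step 6 | {[(2S,3S)-5-formyl-7-methoxy-2-[3-methoxy-4-(triisopropylsilyloxy)phenyl]-2,3-dihydrobenzofuran-3-yl]methyl}[N,N′-ethylenebis(salicylideneiminato)]cobalt | COc1cc([C@H]2Oc3c(OC)cc(C=O)cc3[C@@H]2C[Co-2]456Oc7ccccc7C=[N+]4CC[N+]5=Cc4ccccc4O6)ccc1O[Si](C(C)C)(C(C)C)C(C)C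
F4 | step 9 | ethyl (E)-3-{(2S,3R)-7-methoxy-2-[3-methoxy-4-(triisopropylsilyloxy)phenyl]-3-[(2,2,6,6-tetramethylpiperidin-1-yl)oxymethyl]-2,3-dihydrobenzofuran-5-yl}prop-2-enoate | COc1cc([C@H]2Oc3c(OC)cc(/C=C/C(=O)OCC)cc3[C@@H]2CON4C(C)(C)CCCC4(C)C)ccc1O[Si](C(C)C)(C(C)C)C(C)C
F5 | step 9 | (E)-3-{(2S,3R)-7-methoxy-2-[3-methoxy-4-(triisopropylsilyloxy)phenyl]-3-[(2,2,6,6-tetramethylpiperidin-1-yl)oxymethyl]-2,3-dihydrobenzofuran-5-yl}prop-2-en-1-ol | COc1cc([C@H]2Oc3c(OC)cc(/C=C/CO)cc3[C@@H]2CON4C(C)(C)CCCC4(C)C)ccc1O[Si](C(C)C)(C(C)C)C(C)C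
F6 | step 9 | methyl (E)-3-{(2S,3R)-7-methoxy-2-[3-methoxy-4-(triisopropylsilyloxy)phenyl]-3-[(2,2,6,6-tetramethylpiperidin-1-yl)oxymethyl]-2,3-dihydrobenzofuran-5-yl}allyl carbonate | COc1cc([C@H]2Oc3c(OC)cc(/C=C/COC(=O)OC)cc3[C@@H]2CON4C(C)(C)CCCC4(C)C)ccc1O[Si](C(C)C)(C(C)C)C(C)C
F7 | step 9 | (2S,3R)-5-[(S)-1-(4-formyl-2-iodo-6-methoxyphenoxy)allyl]-7-methoxy-2-[3-methoxy-4-(triisopropylsilyloxy)phenyl]-3-[(2,2,6,6-tetramethylpiperidin-1-yl)oxymethyl]-2,3-dihydrobenzofuran | COc1cc([C@H]2Oc3c(OC)cc([C@H](C=C)Oc4c(OC)cc(C=O)cc4I)cc3[C@@H]2CON5C(C)(C)CCCC5(C)C)ccc1O[Si](C(C)C)(C(C)C)C(C)C
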